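**Assumption (one line):** MeI, t-BuCOCl, TBSOTf and similar are treated as reagents; the sense of induction of (S)-BINAP in step 9 is taken from the usual facial model for cyclic enoates (if it proves reversed, (R)-BINAP is used).

## Retrosynthetic overview

1. The target tetraol comes from LiAlH4 reduction of a cis-fused aryltetralin lactone, which also removes the two catechol pivalates.
2. Ring B is formed last by a cationic Friedel–Crafts closure (C1–C8a) of a 3,4-cis-disubstituted γ-butyrolactone; the 2,3-cis relationship comes from hydrogenating an α-arylidene lactone.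
3. The arylidene lactone comes from a late aldol condensation between the ring A aldehyde (from p-cresol) and a chiral β-[aryl(silyloxy)methyl]butyrolactone.
4. The lactone fragment comes from an aryl Grignard reagent (from resorcinol) and an (R)-formyl lactone, itself made from furan-2(5H)-one by rhodium-catalysed asymmetric vinylation and ozonolysis.
5. Ring order: the two benzene rings are bought and elaborated separately, the lactone ring is present from the start, and ring B is closed at the end.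

## Route

**Step 1**
Reactants: 1 4-methylphenol
Product: 4 3,5-dibromo-4-hydroxybenzaldehyde, via dibromocresol 2 (not isolated), via benzal bromide 3 (not isolated)
Conditions: Br2 (4.1 equiv), 1,2-dichlorobenzene, 35 °C then 150 °C; then H2O, 100 °C
Reagents that add atoms: bromine BrBr; water O
Why: Electrophilic bromination ortho to the phenol, then side-chain bromination of the para-methyl group to the benzal bromide and hydrolysis, gives the aldehyde in one pot.

**Step 2**
Reactants: 4 3,5-dibromo-4-hydroxybenzaldehyde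
Product: 5 4-hydroxy-3,5-dimethoxybenzaldehyde
Conditions: NaOMe (4 equiv), CuCl (10 mol%), DMF/MeOH, 115 °C; then aq. HCl
Reagents that add atoms: sodium methoxide [Na+].[O-]C
Why: Copper-catalysed Ullmann-type methoxylation replaces both aryl bromides flanking the phenoxide.

**Step 3**
Reactants: 5 4-hydroxy-3,5-dimethoxybenzaldehyde
Product: 6 3,4-dihydroxy-5-methoxybenzaldehyde
Conditions: AlCl3 (1.1 equiv), pyridine (4.5 equiv), CH2Cl2, reflux; then 2 M HCl
Reagents that add atoms: none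
Why: The aluminium phenoxide chelates one neighbouring methoxy group and only that methyl is cleaved (Lewis-acid ortho-demethylation); the substrate is symmetric, so one product results.

**Step 4**
Reactants: 6 3,4-dihydroxy-5-methoxybenzaldehyde
Product: 7 5-formyl-3-methoxy-1,2-phenylene bis(2,2-dimethylpropanoate)
Conditions: t-BuCOCl (2.5 equiv), Et3N, DMAP (cat.), CH2Cl2, 0 °C → rt
Reagents that add atoms: pivaloyl chloride CC(C)(C)C(Cl)=O
Why: Acylation of both phenols gives esters that tolerate enolate, acid and hydrogenation conditions, make the two catechol oxygens poor donors for the later ring closure, and fall off in the final hydride step.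

**Step 5**
Reactants: 8 benzene-1,3-diol
Product: 9 1,3-dimethoxybenzene
Conditions: MeI (2.5 equiv), K2CO3, acetone, reflux
Reagents that add atoms: iodomethane CI
Why: Williamson O-methylation of both phenols.

**Step 6**
Reactants: 9 1,3-dimethoxybenzene
Product: 12 2,6-dimethoxyphenol, via aryllithium 10 (not isolated), via boronate ester 11 (not isolated)
Conditions: n-BuLi (1.1 equiv), THF, 0 °C → rt; B(OMe)3, −78 °C → rt; then 30% H2O2, 0 °C → rt
Reagents that add atoms: hydrogen peroxide OO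
Why: Directed ortho-metalation occurs at C2 between the two methoxy groups, and borylation followed by peroxide oxidation (1,2-aryl shift from boron to oxygen) installs the third oxygen.

**Step 7**
Reactants: 12 2,6-dimethoxyphenol
Product: 13 4-bromo-2,6-dimethoxyphenol
Conditions: NBS (1.0 equiv), CH2Cl2, −40 °C → 0 °C
Reagents that add atoms: N-bromosuccinimide O=C1CCC(=O)N1Br
Why: Electrophilic bromination goes para to the free phenol, the only activated open position.

**Step 8**
Reactants: 13 4-bromo-2,6-dimethoxyphenol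
Product: 14 5-bromo-1,2,3-trimethoxybenzene
Conditions: MeI (1.5 equiv), K2CO3, acetone, reflux
Reagents that add atoms: iodomethane CI
Why: Williamson O-methylation of the remaining phenol.

**Step 9**
Reactants: 15 furan-2(5H)-one; 16 potassium trifluoro(vinyl)borate
Product: 17 (S)-4-ethenyloxolan-2-one
Conditions: Rh(acac)(C2H4)2 (3 mol%), (S)-BINAP (3.6 mol%), K[CH2=CHBF3] (2 equiv), dioxane/H2O 10:1, 100 °C
Reagents that add atoms: none
Why: Hayashi–Miyaura asymmetric 1,4-addition, in which the vinylrhodium–(S)-BINAP complex adds to one enantioface of the butenolide β-carbon and so sets the future C2 of the target.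

**Step 10**
Reactants: 17 (S)-4-ethenyloxolan-2-one
Product: 19 (R)-5-oxooxolane-3-carbaldehyde, via secondary ozonide 18 (not isolated)
Conditions: O3, CH2Cl2, −78 °C; then Me2S, −78 °C → rt; used crude and cold
Reagents that add atoms: ozone [O-][O+]=O
Why: Ozonolysis with reductive work-up cuts the vinyl group to the aldehyde without touching the stereocentre (the descriptor changes only through priority).

**Step 11**
Reactants: 14 5-bromo-1,2,3-trimethoxybenzene; 19 (R)-5-oxooxolane-3-carbaldehyde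
Product: 21 (4R)-4-[hydroxy(3,4,5-trimethoxyphenyl)methyl]oxolan-2-one (both carbinol epimers), via aryl Grignard reagent 20 (not isolated)
Conditions: 14, Mg turnings (I2 cat.), THF, 40 °C; then add to 19, THF, −78 °C, 1 h; AcOH (1.2 equiv) at −78 °C, then H2O
Reagents that add atoms: none
Why: Grignard 1,2-addition at −78 °C is selective for the aldehyde over the lactone and faster than enolisation; the new carbinol centre forms as a mixture, which does not matter because it is ionised in step 16.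

**Step 12**
Reactants: 21 (4R)-4-[hydroxy(3,4,5-trimethoxyphenyl)methyl]oxolan-2-one
Product: 22 (4R)-4-[(tert-butyldimethylsilyloxy)(3,4,5-trimethoxyphenyl)methyl]oxolan-2-one
Conditions: TBSOTf (1.3 equiv), 2,6-lutidine (2 equiv), CH2Cl2, −78 °C → 0 °C
Reagents that add atoms: tert-butyldimethylsilyl triflate CC(C)(C)[Si](C)(C)OS(=O)(=O)C(F)(F)F
Why: Silylation masks the benzylic alcohol so that it cannot translactonise or quench the enolate, and leaves a group that ionises under acid later.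

**Step 13**
Reactants: 22 (4R)-4-[(tert-butyldimethylsilyloxy)(3,4,5-trimethoxyphenyl)methyl]oxolan-2-one; 7 5-formyl-3-methoxy-1,2-phenylene bis(2,2-dimethylpropanoate)
Product: 24 (4R)-3-{[3,4-bis(pivaloyloxy)-5-methoxyphenyl](hydroxy)methyl}-4-[(tert-butyldimethylsilyloxy)(3,4,5-trimethoxyphenyl)methyl]oxolan-2-one (3,4-trans; mixture at the new carbinol), via lithium enolate 23 (not isolated)
Conditions: LiN(i-Pr)2 (1.1 equiv), THF, −78 °C, 45 min; then 7 in THF, −78 °C, 1 h; AcOH quench at −78 °C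
Reagents that add atoms: none
Why: Aldol addition of the lactone lithium enolate joins the two halves; the aldehyde reacts far faster than the hindered aryl pivalates, and the new centres are erased in step 14.

**Step 14**
Reactants: 24 aldol adduct
Product: 26 (4R,E)-3-[3,4-bis(pivaloyloxy)-5-methoxybenzylidene]-4-[(tert-butyldimethylsilyloxy)(3,4,5-trimethoxyphenyl)methyl]oxolan-2-one, via mesylate 25 (not isolated)
Conditions: MsCl (1.5 equiv), Et3N (3 equiv), CH2Cl2, 0 °C; then DBU (2 equiv), 0 °C → rt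
Reagents that add atoms: none
Why: Mesylation and E1cB elimination give the conjugated (E)-arylidene lactone (aryl anti to the carbonyl) with the C4 stereocentre untouched.

**Step 15**
Reactants: 26 (E)-arylidene lactone
Product: 27 (3S,4R)-3-[3,4-bis(pivaloyloxy)-5-methoxybenzyl]-4-[(tert-butyldimethylsilyloxy)(3,4,5-trimethoxyphenyl)methyl]oxolan-2-one
Conditions: H2 (1 atm), Pd/C (10 wt% Pd, 5 mol%), EtOAc, rt
Reagents that add atoms: none
Why: Heterogeneous syn-hydrogenation delivers hydrogen to the lactone face opposite the bulky C4 substituent, so the new C3–H is trans to it and the two carbon substituents end up cis (this sets C3 of the target).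

**Step 16**
Reactants: 27 cis-lactone
Product: 29 (3aR,4S,9aS)-7-methoxy-5,6-bis(pivaloyloxy)-4-(3,4,5-trimethoxyphenyl)-3a,4,9,9a-tetrahydronaphtho[2,3-c]furan-1(3H)-one, via benzylic cation 28 (not isolated)
Conditions: CF3CO2H/CH2Cl2 1:4, 0 °C → rt
Reagents that add atoms: none
Why: Acid ionises the benzylic silyl ether and the cation closes ring B by intramolecular Friedel–Crafts alkylation at the ring A carbon para to OMe (the acyloxy groups donate poorly and attack ortho to OMe would twist it out of conjugation); the aryl group enters pseudoaxial, anti to the C3a CH2O arm, to avoid peri strain with the C5 ester, giving the 1,2-trans centre (this sets C1 of the target).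

**Step 17**
Reactants: 29 tetracyclic lactone
Product: 30 (1S,2R,3S)-2,3-bis(hydroxymethyl)-6-methoxy-1-(3,4,5-trimethoxyphenyl)-1,2,3,4-tetrahydronaphthalene-7,8-diol
Conditions: LiAlH4 (6 equiv), THF, 0 °C → rt; aq. KNaC4H4O6, then 1 M HCl to pH 4 under N2
Reagents that add atoms: none
Why: Hydride reduction opens the lactone to the two hydroxymethyl groups and cleaves both aryl pivalates in the same pot, with no stereocentre involved.

## Compound list

1 | 4-methylphenol (p-cresol) | Cc1ccc(O)cc1 | starting material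
2 | 2,6-dibromo-4-methylphenol | Cc1cc(Br)c(O)c(Br)c1 | intermediate (not isolated)
3 | 2,6-dibromo-4-(dibromomethyl)phenol | BrC(Br)c1cc(Br)c(O)c(Br)c1 | intermediate (not isolated)
4 | 3,5-dibromo-4-hydroxybenzaldehyde | O=Cc1cc(Br)c(O)c(Br)c1 | intermediate
5 | 4-hydroxy-3,5-dimethoxybenzaldehyde | COc1cc(C=O)cc(OC)c1O | intermediate
6 | 3,4-dihydroxy-5-methoxybenzaldehyde | COc1cc(C=O)cc(O)c1O | intermediate
7 | 5-formyl-3-methoxy-1,2-phenylene bis(2,2-dimethylpropanoate) | COc1cc(C=O)cc(OC(=O)C(C)(C)C)c1OC(=O)C(C)(C)C | intermediate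
8 | benzene-1,3-diol (resorcinol) | Oc1cccc(O)c1 | starting material
9 | 1,3-dimethoxybenzene | COc1cccc(OC)c1 | intermediate
10 | (2,6-dimethoxyphenyl)lithium | COc1cccc(OC)c1[Li] | intermediate (not isolated)
11 | dimethyl (2,6-dimethoxyphenyl)boronate | COB(OC)c1c(OC)cccc1OC | intermediate (not isolated)
12 | 2,6-dimethoxyphenol | COc1cccc(OC)c1O | intermediate
13 | 4-bromo-2,6-dimethoxyphenol | COc1cc(Br)cc(OC)c1O | intermediate
14 | 5-bromo-1,2,3-trimethoxybenzene | COc1cc(Br)cc(OC)c1OC | intermediate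
15 | furan-2(5H)-one | O=C1OCC=C1 | starting material
16 | potassium trifluoro(vinyl)borate | [K+].F[B-](F)(F)C=C | starting material
17 | (S)-4-ethenyloxolan-2-one | C=C[C@H]1COC(=O)C1 | intermediate
18 | (4R)-4-(1,2,4-trioxolan-3-yl)oxolan-2-one (secondary ozonide, both ozonide epimers) | O1OCOC1[C@H]1COC(=O)C1 | intermediate (not isolated)
19 | (R)-5-oxooxolane-3-carbaldehyde | O=C[C@H]1COC(=O)C1 | intermediate
20 | (3,4,5-trimethoxyphenyl)magnesium bromide | COc1cc([Mg]Br)cc(OC)c1OC | intermediate (not isolated)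
21 | (4R)-4-[hydroxy(3,4,5-trimethoxyphenyl)methyl]oxolan-2-one, both carbinol epimers | COc1cc(cc(OC)c1OC)C(O)[C@H]1COC(=O)C1 | intermediate
22 | (4R)-4-[(tert-butyldimethylsilyloxy)(3,4,5-trimethoxyphenyl)methyl]oxolan-2-one | COc1cc(cc(OC)c1OC)C(O[Si](C)(C)C(C)(C)C)[C@H]1COC(=O)C1 | intermediate
23 | lithium (4R)-4-[(tert-butyldimethylsilyloxy)(3,4,5-trimethoxyphenyl)methyl]-4,5-dihydrofuran-2-olate | COc1cc(cc(OC)c1OC)C(O[Si](C)(C)C(C)(C)C)[C@H]1COC([O-])=C1.[Li+] | intermediate (not isolated)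
24 | (4R)-3-{[3,4-bis(pivaloyloxy)-5-methoxyphenyl](hydroxy)methyl}-4-[(tert-butyldimethylsilyloxy)(3,4,5-trimethoxyphenyl)methyl]oxolan-2-one, 3,4-trans, carbinol mixture | COc1cc(cc(OC)c1OC)C(O[Si](C)(C)C(C)(C)C)[C@H]1COC(=O)C1C(O)c1cc(OC)c(OC(=O)C(C)(C)C)c(OC(=O)C(C)(C)C)c1 | intermediate
25 | methanesulfonate of 24 | COc1cc(cc(OC)c1OC)C(O[Si](C)(C)C(C)(C)C)[C@H]1COC(=O)C1C(OS(C)(=O)=O)c1cc(OC)c(OC(=O)C(C)(C)C)c(OC(=O)C(C)(C)C)c1 | intermediate (not isolated)
26 | (4R,E)-3-[3,4-bis(pivaloyloxy)-5-methoxybenzylidene]-4-[(tert-butyldimethylsilyloxy)(3,4,5-trimethoxyphenyl)methyl]oxolan-2-one | COc1cc(cc(OC)c1OC)C(O[Si](C)(C)C(C)(C)C)[C@H]1COC(=O)/C1=C/c1cc(OC)c(OC(=O)C(C)(C)C)c(OC(=O)C(C)(C)C)c1 | intermediate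
27 | (3S,4R)-3-[3,4-bis(pivaloyloxy)-5-methoxybenzyl]-4-[(tert-butyldimethylsilyloxy)(3,4,5-trimethoxyphenyl)methyl]oxolan-2-one (3,4-cis) | COc1cc(cc(OC)c1OC)C(O[Si](C)(C)C(C)(C)C)[C@H]1COC(=O)[C@H]1Cc1cc(OC)c(OC(=O)C(C)(C)C)c(OC(=O)C(C)(C)C)c1 | intermediate
28 | 3,4,5-trimethoxybenzylic cation of 27 (trifluoroacetate counter-ion) | COc1cc(cc(OC)c1OC)[CH+][C@H]1COC(=O)[C@H]1Cc1cc(OC)c(OC(=O)C(C)(C)C)c(OC(=O)C(C)(C)C)c1.[O-]C(=O)C(F)(F)F | intermediate (not isolated)
29 | (3aR,4S,9aS)-7-methoxy-5,6-bis(pivaloyloxy)-4-(3,4,5-trimethoxyphenyl)-3a,4,9,9a-tetrahydronaphtho[2,3-c]furan-1(3H)-one (cis-fused lactone, aryl trans to C3a CH2O) | COc1cc2c(c(OC(=O)C(C)(C)C)c1OC(=O)C(C)(C)C)[C@H](c1cc(OC)c(OC)c(OC)c1)[C@H]1COC(=O)[C@H]1C2 | intermediate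
30 | (1S,2R,3S)-2,3-bis(hydroxymethyl)-6-methoxy-1-(3,4,5-trimethoxyphenyl)-1,2,3,4-tetrahydronaphthalene-7,8-diol | COc1cc2c(c(O)c1O)[C@H](c1cc(OC)c(OC)c(OC)c1)[C@@H](CO)[C@@H](CO)C2 | target

## Step count and risks

Total step count: 17. Longest linear sequence: 11 steps (5, 6, 7, 8, 11, 12, 13, 14, 15, 16, 17).

**Step 16 (ring closure) is the most likely to fail.** The two open ring A positions are electronically similar, so closure ortho to OMe may compete, and the deactivated ring may react slowly. The fallback moves the C8 oxygen to after ring closure, so that closure can only go para to OMe. It sets out from 1 and 22 and comes back at 30.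
- p-Cresol 1 is monobrominated (Br2, CH2Cl2, 0 °C) to 2-bromo-4-methylphenol F10 and methoxylated (NaOMe, CuCl, DMF/MeOH) to 2-methoxy-4-methylphenol F11.
- Oxidation of the methyl group (DDQ, MeOH, then aq. acid) gives 4-hydroxy-3-methoxybenzaldehyde F12, which is acylated (t-BuCOCl, Et3N) to 4-formyl-2-methoxyphenyl pivalate F13.
- Enolate 23 (from 22) adds to F13 to give aldol adduct F14, which is dehydrated through mesylate F15 to benzylidene lactone F16 and hydrogenated (H2, Pd/C) to cis-lactone F17.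
- CF3CO2H closes ring B to the 7-methoxy-6-pivaloyloxy lactone F18, and K2CO3/MeOH frees phenol F19.
- The single free ortho position of F19 is formylated (MgCl2, Et3N, (CH2O)n, MeCN, reflux) to hydroxy-aldehyde F20, and Dakin oxidation (H2O2, NaOH, then acid) gives catechol lactone F21.
- LiAlH4 reduction of F21 gives 30.

**Step 9 (asymmetric vinylation)** may fail because furan-2(5H)-one is a sluggish acceptor and vinyl transfer can give modest ee; the aldehyde of step 10 is also configurationally fragile. The fallback builds the C1–C2 bond and the C2 centre by carbonyl allylation. It sets out from 5 and comes back at 22, replacing steps 9–12.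
- O-Methylation of 5 (MeI, K2CO3, DMF) gives 3,4,5-trimethoxybenzaldehyde F1.
- Iridium-catalysed anti-selective (hydroxymethyl)allylation with 4-vinyl-1,3-dioxolan-2-one ([Ir(cod)Cl]2, SEGPHOS enantiomer chosen for the 1S,2R product, 4-cyano-3-nitrobenzoic acid, K3PO4, i-PrOH, THF, 60 °C) gives (1S,2R)-2-ethenyl-1-(3,4,5-trimethoxyphenyl)propane-1,3-diol F2.
- Both hydroxyls are silylated (TBSOTf, 2,6-lutidine) to bis-silyl ether F3.
- Hydroboration–oxidation (9-BBN, then NaOH/H2O2) gives primary alcohol F4, and TEMPO/PhI(OAc)2 in MeCN/H2O gives acid F5.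
- HF·pyridine removes the primary silyl ether selectively and the hydroxy acid closes to 22 (as a single carbinol epimer).

**Step 15 (hydrogenation)** may give an incomplete cis preference or cleave the electron-rich benzylic silyl ether. The fallback sets C3 by alkylation and kinetic protonation. It sets out from 7 (with 22) and comes back at 27, replacing steps 13–15.
- NaBH4 (MeOH/THF, 0 °C) reduces 7 to 5-(hydroxymethyl)-3-methoxy-1,2-phenylene dipivalate F6, and PBr3 (Et2O, 0 °C) gives benzyl bromide F7.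
- Enolate 23 is alkylated with F7 (THF/DMPU, −78 °C) to the 3,4-trans lactone F8.
- F8 is deprotonated again (LiN(i-Pr)2, −78 °C) to lithium enolate F9, which is protonated from the face away from the C4 substituent by 2,6-di-tert-butyl-4-methylphenol to give 27.

## Further compounds

F1 | step 9 | 3,4,5-trimethoxybenzaldehyde | COc1cc(C=O)cc(OC)c1OC
F2 | step 9 | (1S,2R)-2-ethenyl-1-(3,4,5-trimethoxyphenyl)propane-1,3-diol | COc1cc(cc(OC)c1OC)[C@@H](O)[C@@H](CO)C=C
F3 | step 9 | (1S,2R)-1,3-bis(tert-butyldimethylsilyloxy)-2-ethenyl-1-(3,4,5-trimethoxyphenyl)propane | COc1cc(cc(OC)c1OC)[C@@H](O[Si](C)(C)C(C)(C)C)[C@@H](CO[Si](C)(C)C(C)(C)C)C=C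
F4 | step 9 | (3R,4S)-4-(tert-butyldimethylsilyloxy)-3-[(tert-butyldimethylsilyloxy)methyl]-4-(3,4,5-trimethoxyphenyl)butan-1-ol | COc1cc(cc(OC)c1OC)[C@@H](O[Si](C)(C)C(C)(C)C)[C@@H](CO[Si](C)(C)C(C)(C)C)CCO
F5 | step 9 | (3R,4S)-4-(tert-butyldimethylsilyloxy)-3-[(tert-butyldimethylsilyloxy)methyl]-4-(3,4,5-trimethoxyphenyl)butanoic acid | COc1cc(cc(OC)c1OC)[C@@H](O[Si](C)(C)C(C)(C)C)[C@@H](CO[Si](C)(C)C(C)(C)C)CC(=O)O
F6 | step 15 | 5-(hydroxymethyl)-3-methoxy-1,2-phenylene bis(2,2-dimethylpropanoate) | COc1cc(CO)cc(OC(=O)C(C)(C)C)c1OC(=O)C(C)(C)C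
F7 | step 15 | 5-(bromomethyl)-3-methoxy-1,2-phenylene bis(2,2-dimethylpropanoate) | COc1cc(CBr)cc(OC(=O)C(C)(C)C)c1OC(=O)C(C)(C)C
F8 | step 15 | (3R,4R)-3-[3,4-bis(pivaloyloxy)-5-methoxybenzyl]-4-[(tert-butyldimethylsilyloxy)(3,4,5-trimethoxyphenyl)methyl]oxolan-2-one (3,4-trans) | COc1cc(cc(OC)c1OC)C(O[Si](C)(C)C(C)(C)C)[C@H]1COC(=O)[C@@H]1Cc1cc(OC)c(OC(=O)C(C)(C)C)c(OC(=O)C(C)(C)C)c1
F9 | step 15 | lithium enolate of F8 | COc1cc(cc(OC)c1OC)C(O[Si](C)(C)C(C)(C)C)[C@H]1COC([O-])=C1Cc1cc(OC)c(OC(=O)C(C)(C)C)c(OC(=O)C(C)(C)C)c1.[Li+]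
F10 | step 16 | 2-bromo-4-methylphenol | Cc1ccc(O)c(Br)c1
F11 | step 16 | 2-methoxy-4-methylphenol | COc1cc(C)ccc1O
F12 | step 16 | 4-hydroxy-3-methoxybenzaldehyde | COc1cc(C=O)ccc1O
F13 | step 16 | 4-formyl-2-methoxyphenyl 2,2-dimethylpropanoate | COc1cc(C=O)ccc1OC(=O)C(C)(C)C
F14 | step 16 | (4R)-3-{hydroxy[3-methoxy-4-(pivaloyloxy)phenyl]methyl}-4-[(tert-butyldimethylsilyloxy)(3,4,5-trimethoxyphenyl)methyl]oxolan-2-one | COc1cc(cc(OC)c1OC)C(O[Si](C)(C)C(C)(C)C)[C@H]1COC(=O)C1C(O)c1ccc(OC(=O)C(C)(C)C)c(OC)c1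
F15 | step 16 | methanesulfonate of F14 | COc1cc(cc(OC)c1OC)C(O[Si](C)(C)C(C)(C)C)[C@H]1COC(=O)C1C(OS(C)(=O)=O)c1ccc(OC(=O)C(C)(C)C)c(OC)c1
F16 | step 16 | (4R,E)-3-[3-methoxy-4-(pivaloyloxy)benzylidene]-4-[(tert-butyldimethylsilyloxy)(3,4,5-trimethoxyphenyl)methyl]oxolan-2-one | COc1cc(cc(OC)c1OC)C(O[Si](C)(C)C(C)(C)C)[C@H]1COC(=O)/C1=C/c1ccc(OC(=O)C(C)(C)C)c(OC)c1
F17 | step 16 | (3S,4R)-3-[3-methoxy-4-(pivaloyloxy)benzyl]-4-[(tert-butyldimethylsilyloxy)(3,4,5-trimethoxyphenyl)methyl]oxolan-2-one | COc1cc(cc(OC)c1OC)C(O[Si](C)(C)C(C)(C)C)[C@H]1COC(=O)[C@H]1Cc1ccc(OC(=O)C(C)(C)C)c(OC)c1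
F18 | step 16 | (3aR,4S,9aS)-7-methoxy-6-(pivaloyloxy)-4-(3,4,5-trimethoxyphenyl)-3a,4,9,9a-tetrahydronaphtho[2,3-c]furan-1(3H)-one | COc1cc2c(cc1OC(=O)C(C)(C)C)[C@H](c1cc(OC)c(OC)c(OC)c1)[C@H]1COC(=O)[C@H]1C2
F19 | step 16 | (3aR,4S,9aS)-6-hydroxy-7-methoxy-4-(3,4,5-trimethoxyphenyl)-3a,4,9,9a-tetrahydronaphtho[2,3-c]furan-1(3H)-one | COc1cc2c(cc1O)[C@H](c1cc(OC)c(OC)c(OC)c1)[C@H]1COC(=O)[C@H]1C2
F20 | step 16 | (3aR,4S,9aS)-6-hydroxy-7-methoxy-1-oxo-4-(3,4,5-trimethoxyphenyl)-1,3,3a,4,9,9a-hexahydronaphtho[2,3-c]furan-5-carbaldehyde | COc1cc2c(c(C=O)c1O)[C@H](c1cc(OC)c(OC)c(OC)c1)[C@H]1COC(=O)[C@H]1C2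
F21 | step 16 | (3aR,4S,9aS)-5,6-dihydroxy-7-methoxy-4-(3,4,5-trimethoxyphenyl)-3a,4,9,9a-tetrahydronaphtho[2,3-c]furan-1(3H)-one | COc1cc2c(c(O)c1O)[C@H](c1cc(OC)c(OC)c(OC)c1)[C@H]1COC(=O)[C@H]1C2
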